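6 questions on 3 flasks come down to one: where does each flask stall?

| flask | starting material | reagent | second substrate | protic impurity | remark | time |
|---|---|---|---|---|---|---|
| epsilon | 0.62 M | 0.83 M | 0.62 M | 0.124 M | run made earlier |  |
| summer | 0.62 M | 0.740 M | 0.620 M | 0.124 M |  | 2.0 h |
| midnight | 0.62 M | 1.50 M | 0.620 M | 0.124 M |  | 2.0 h |
| dusk | 0.62 M | 3.00 M | 0.620 M | 0.124 M |  | 2.0 h |

epsilon run (percent of the starting material charged)

| time / min | starting material / % | target / % |
|---|---|---|
| 15.0 | 73 | 17 |
| 30.0 | 64 | 24 |
| 50.0 | 55 | 33 |
| 60.0 | 53 | 33 |
| 80.0 | 51 | 35 |

(scatter of a reading: 2 percentage points)

- a reading or a percentage of target counts all its forms, free or not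
- a reading of starting material is of its free form alone

- which of these there is most of at the end, counted by the starting material in it, summer (starting material / target)
- which of these there is most of at the end, counted by the starting material in it, midnight (starting material / target)
- which of these there is most of at the end, counted by the starting material in it, dusk (starting material / target)
- amount of the one of these that there is most of at the end, in percent of the starting material charged, summer
- amount of the one of these that there is most of at the end, in percent of the starting material charged, midnight
- amount of the one of these that there is most of at the end, in percent of the starting material charged, dusk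

Epsilon levels off: target reads 33% and then 35%, the scatter being 2 percentage points, with starting material at 51% at the last reading. I read this as a balance among target, free starting material and free reagent. Let x be target, a free starting material and β free reagent, each as a fraction of the starting material charge. On that scale ρ is the reagent charge, 2.42 at midnight. Each step below gives a quadratic in x.

1. Main step. Starting material and reagent give target reversibly, one reagent each, so a = 1 − x and β = ρ − x. Fitted to the last epsilon reading, x/(aβ) is 0.545, and midnight comes to x = 51.0%.

2. Second substrate. Its charge equals that of the starting material, and I let it hold reagent the same way, so β = ρ − 2x. Epsilon then keeps 47.7% of its reagent free. Refitted, the constant is 0.843, and midnight rises to 53.3%.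

3. The gap. The last epsilon readings fall short of the charge by 14.0%. Held per target, this makes a = 1 − hx with h = 1.40. Epsilon now reads 1.07 for x/(aβ), and this I carry: the stall number, target over free starting material over free reagent, an apparent equilibrium constant. Midnight falls to 48.9%.

4. The rest. Protic impurity has the same charge in every flask, so I let its effect stand inside the stall number. The asked 2.0 h is longer than the 80.0 min of the last reading, so I take each flask as stalled.

My reckoning: summer has target 32.3% and more starting material, 54.8%. Midnight has more target, with starting material 31.6%. Dusk has more target too, 60.4%, with starting material 15.5%.

The forecast, holding that “the reagent has run out rather than the substrate”, says starting material at 58% for summer, target at 62% for midnight and target at 85% for dusk.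

The flasks give starting material at 55.4% in summer, target at 52.2% at midnight and target at 69.5% at dusk.

    second substrate + reagent ⇌ second product (K = 2.40 M⁻¹, k = 6.00 × 10⁻⁴ M⁻¹ s⁻¹)
    2 starting material → self-condensation product (k = 2.90 × 10⁻⁷ M⁻¹ s⁻¹)
    starting material + target ⇌ idle adduct, settled at all times (K = 1.40 M⁻¹)
    second substrate + protic impurity → quenched substrate (k = 7.70 × 10⁻⁴ M⁻¹ s⁻¹)
    starting material + reagent ⇌ target (K = 1.40 M⁻¹, k = 3.90 × 10⁻⁴ M⁻¹ s⁻¹)

My dusk target is lower than the 69.5% found. At dusk h is 1.15, not 1.40, while the stall number, taken with the free reagent in that flask, is 1.02; at midnight it is 1.11. The neighbour is summer with 1.9 M of reagent, so ρ is 3.06. The same quadratic gives target 53.6% and starting material 25.0%. That flask holds most target, 58.5%, beside 29.5% starting material.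

(The data were computed on assumed constants, noise included.)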